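Locants used throughout: C1 = C(OH)(iPr); C2, C3 = CH2 of the cyclopentane; C4 = ring-fusion C(CH3); C5 = CH2; C6, C7 = epoxide carbons (C7 carries CH3); C8 = CHOH; C9 = CH–O–aroyl; C10 = ring-fusion CH; five-membered ring C1–C2–C3–C4–C10, seven-membered ring C4–C5–C6–C7–C8–C9–C10.
Retrosynthesis: the silyl groups and the ester C–O bond are cut first, then C9–O/C10–H (hydroboration), the epoxide, C8–O (allylic oxidation, reduction) and C1–isopropyl (addition to a ketone); the bicyclic dienone that remains is cut at C10–C4 and C9–C8 together.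
Enabling feature: the seven-membered ring is a five-carbon run C4–C5–C6–C7–C8 closed by the two-carbon unit C9–C10, and C10 is tied to C4 a second time through C1–C2–C3; a vinylcyclopropane (ring C4–C5–C6, alkene C7=C8) with an ynone C9≡C10–C1(=O) on a three-atom tether from the quaternary ring carbon C4 is therefore a (5+2) precursor that closes both rings in one rhodium-catalysed event.
Forward order: nerol → cyclopropane C4–C5–C6 → isopropenyl group and ynone arm → (5+2) cycloaddition (both rings) → isopropyl at C1 → oxygen at C8 → epoxide → C9–OH/C10–H → ester → desilylation.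
Stereochemistry: C4 from the asymmetric Simmons–Smith cyclopropanation of nerol, carried through the cycloaddition with retention; C1 by addition anti to the C4 methyl; C8 by a reagent-controlled Corey–Bakshi–Shibata reduction; the epoxide anti to the C8 silyl ether; C9 and C10 by syn hydroboration on the face opposite the C4 methyl and the C8 silyl ether.

Key step: step 8

Remark on the chemistry: the sense of induction of the dioxaborolane ligand (step 1) and of the oxazaborolidine (step 11) is assigned from the accepted transition-state models, and 4-[(tert-butyldimethylsilyl)oxy]benzoic acid is taken as a purchasable reagent.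

Step 1
Reactants: 1 nerol, (2Z)-3,7-dimethylocta-2,6-dien-1-ol
Product: 2 [(1S,2R)-2-methyl-2-(4-methylpent-3-en-1-yl)cyclopropyl]methanol
Conditions: Et2Zn, CH2I2, DME, (4R,5R)-2-butyl-N,N,N′,N′-tetramethyl-1,3,2-dioxaborolane-4,5-dicarboxamide (1.2 equiv), CH2Cl2, −10 °C to rt
Reagents that add atoms: diiodomethane, ICI
Why: Asymmetric Simmons–Smith cyclopropanation (dioxaborolane-mediated, Charette form): methylene is delivered syn and stereospecifically to the allylic-alcohol alkene only, so the Z geometry fixes CH2OH cis to the homoprenyl chain and the ligand fixes the absolute configuration of the quaternary carbon (future C4) and of C6.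

Step 2
Reactants: 2 [(1S,2R)-2-methyl-2-(4-methylpent-3-en-1-yl)cyclopropyl]methanol
Product: 4 (1S,2R)-2-methyl-2-(4-methylpent-3-en-1-yl)cyclopropane-1-carboxylic acid, via aldehyde 3 (not isolated)
Conditions: TEMPO (0.2 equiv), PhI(OAc)2 (2.2 equiv), MeCN/H2O, rt
Reagents that add atoms: water, O
Why: Nitroxyl-mediated oxidation of a primary alcohol to the acid through the aldehyde hydrate should leave the trisubstituted alkene and the cyclopropane stereocenters untouched.

Step 3
Reactants: 4 (1S,2R)-2-methyl-2-(4-methylpent-3-en-1-yl)cyclopropane-1-carboxylic acid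
Product: 6 1-[(1S,2R)-2-methyl-2-(4-methylpent-3-en-1-yl)cyclopropyl]ethan-1-one, via gem-diolate 5 (not isolated)
Conditions: MeLi (3 equiv), Et2O, 0 °C; then aq. NH4Cl
Reagents that add atoms: methyllithium, [Li]C
Why: Addition of methyllithium to the lithium carboxylate gives a stable gem-diolate that collapses to the methyl ketone only on work-up (classical acid-to-methyl-ketone conversion), and the cyclopropyl α-hydrogen is too weakly acidic to epimerise.

Step 4
Reactants: 6 1-[(1S,2R)-2-methyl-2-(4-methylpent-3-en-1-yl)cyclopropyl]ethan-1-one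
Product: 8 3-[(1R,2S)-2-acetyl-1-methylcyclopropyl]propanal, via ozonide 7 (not isolated)
Conditions: O3, CH2Cl2, −78 °C; then PPh3, −78 °C to rt
Reagents that add atoms: ozone, [O-][O+]=O
Why: Ozonolysis with reductive work-up cleaves the only alkene, releasing acetone and the aldehyde carbon that becomes C1, while ketone and cyclopropane are inert.

Step 5
Reactants: 8 3-[(1R,2S)-2-acetyl-1-methylcyclopropyl]propanal
Product: 9 1-[(1S,2R)-2-(3-hydroxypent-4-yn-1-yl)-2-methylcyclopropyl]ethan-1-one (both carbinol epimers)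
Conditions: HC≡CMgBr (1.1 equiv), THF, −78 °C
Reagents that add atoms: ethynylmagnesium bromide, C#C[Mg]Br
Why: Grignard addition at low temperature should select the aldehyde over the hindered cyclopropyl methyl ketone, and the new carbinol center is of no consequence because it is oxidised in step 7.

Step 6
Reactants: 9 1-[(1S,2R)-2-(3-hydroxypent-4-yn-1-yl)-2-methylcyclopropyl]ethan-1-one
Product: 10 5-[(1R,2R)-1-methyl-2-(prop-1-en-2-yl)cyclopropyl]pent-1-yn-3-ol (both carbinol epimers)
Conditions: Ph3PCH3Br (4 equiv), KOtBu (3.8 equiv), THF, 0 °C to rt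
Reagents that add atoms: methylenetriphenylphosphorane, C=P(c1ccccc1)(c1ccccc1)c1ccccc1
Why: Wittig methylenation of the methyl ketone with excess ylide (hydroxyl and alkyne C–H are only deprotonated) installs the isopropenyl group, that is C7=C8 with its methyl.

Step 7
Reactants: 10 5-[(1R,2R)-1-methyl-2-(prop-1-en-2-yl)cyclopropyl]pent-1-yn-3-ol
Product: 11 5-[(1R,2R)-1-methyl-2-(prop-1-en-2-yl)cyclopropyl]pent-1-yn-3-one
Conditions: Dess–Martin periodinane, NaHCO3, CH2Cl2, 0 °C to rt
Reagents that add atoms: none
Why: Dess–Martin oxidation of a secondary propargylic alcohol gives the terminal ynone under buffered conditions that should leave the vinylcyclopropane intact.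

Step 8
Reactants: 11 5-[(1R,2R)-1-methyl-2-(prop-1-en-2-yl)cyclopropyl]pent-1-yn-3-one
Product: 12 (3aR)-3a,6-dimethyl-3,3a,4,7-tetrahydroazulen-1(2H)-one
Conditions: [Rh(CO)2Cl]2 (5 mol %), ClCH2CH2Cl (0.01 M), 70 °C
Reagents that add atoms: none
Why: Proposed new method: monovalent rhodium should insert into the C4–C6 bond of the cyclopropane, which the isopropenyl group activates, to give a trivalent σ-alkyl/π-allyl rhodacycle bound to C4 and, through the allyl unit C6–C7–C8, to C8; the tethered ynone then inserts and reductive elimination releases the cyclohepta-1,4-diene, so that C10–C4 and C9–C8 arise in one catalytic event. The closest known reaction type is the rhodium-catalysed intramolecular (5+2) cycloaddition of vinylcyclopropanes with alkynes tethered through the alkene terminus, together with the (5+2) mode shown by vinylcyclopropanes that carry an alkene on a ring-carbon tether cis to the vinyl group; an alkyne partner on a tether from a fully substituted ring carbon has not been shown. The five-membered ring closes in the exo sense, the proximal alkyne carbon C10 being joined to C4 across the three-atom tether C1–C2–C3, and the seven-membered ring closes when the distal alkyne carbon C9 is coupled with the allyl terminus C8 out of the eight-membered rhodacycle, the cis C6=C7 bond ending up in the ring. The one stereocenter of the product, C4, is not created here but carried over: insertion of the metal and the C–C bond formation at C4 both go with retention, so the configuration set in step 1 decides it. The step needs cleavage of the more substituted C4–C6 bond and the (5+2) instead of the (3+2) outcome: only the rhodacycle from C4–C6 cleavage brings the metal within reach of the alkyne while opening of C5–C6 is reversible and leads nowhere, and the cis relation of tether and isopropenyl group together with the 2-methyl substituent favours the anti allyl geometry that a cis-cycloheptene requires.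

Step 9
Reactants: 12 (3aR)-3a,6-dimethyl-3,3a,4,7-tetrahydroazulen-1(2H)-one
Product: 13 (1R,3aR)-3a,6-dimethyl-1-(propan-2-yl)-1,2,3,3a,4,7-hexahydroazulen-1-ol (C1–OH cis to the C4 methyl)
Conditions: iPrMgCl (3 equiv), CeCl3 (3 equiv), THF, −78 °C
Reagents that add atoms: isopropylmagnesium chloride, CC(C)[Mg]Cl
Why: Organocerium 1,2-addition suppresses enolisation and conjugate addition, and the reagent should approach C1 from the face opposite the pseudo-axial C4 methyl (1,3 across the five-membered ring), which places the hydroxyl cis to that methyl.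

Step 10
Reactants: 13 (1R,3aR)-3a,6-dimethyl-1-(propan-2-yl)-1,2,3,3a,4,7-hexahydroazulen-1-ol
Product: 15 (1R,3aR)-1-hydroxy-3a,6-dimethyl-1-(propan-2-yl)-2,3,3a,4-tetrahydroazulen-7(1H)-one (C8 ketone), via allylic alcohol 14 (not isolated)
Conditions: SeO2 (0.5 equiv), t-BuOOH, CH2Cl2, 0 °C to rt; then MnO2, rt
Reagents that add atoms: tert-butyl hydroperoxide, CC(C)(C)OO (its oxygen is passed on by SeO2, O=[Se]=O)
Why: SeO2 allylic oxidation (ene reaction at the electron-rich C6=C7 bond, then 2,3-sigmatropic shift) should hydroxylate the doubly allylic CH2 next to the more substituted alkene carbon, and MnO2 oxidises the bis-allylic alcohol to the cross-conjugated dienone, so the C8 configuration of 14 does not matter.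

Step 11
Reactants: 15 (1R,3aR)-1-hydroxy-3a,6-dimethyl-1-(propan-2-yl)-2,3,3a,4-tetrahydroazulen-7(1H)-one
Product: 16 (1R,3aR,7S)-3a,6-dimethyl-1-(propan-2-yl)-1,2,3,3a,4,7-hexahydroazulene-1,7-diol (C8–OH cis to the C4 methyl)
Conditions: (R)-2-methyl-CBS-oxazaborolidine (0.3 equiv), catecholborane, toluene, −78 °C; then MeOH
Reagents that add atoms: none
Why: Corey–Bakshi–Shibata reduction is a 1,2-reduction under reagent control; with the 2-methyl-substituted alkenyl flank (C7) as the large group and the CH=C flank (C9) as the small one, the (R)-catalyst should deliver hydride to the face that gives the (S)-carbinol.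

Step 12
Reactants: 16 (1R,3aR,7S)-3a,6-dimethyl-1-(propan-2-yl)-1,2,3,3a,4,7-hexahydroazulene-1,7-diol
Product: 17 (1R,3aR,7S)-7-[(tert-butyldimethylsilyl)oxy]-3a,6-dimethyl-1-(propan-2-yl)-1,2,3,3a,4,7-hexahydroazulen-1-ol
Conditions: TBSCl, imidazole, DMF, rt
Reagents that add atoms: tert-butyldimethylsilyl chloride, CC(C)(C)[Si](C)(C)Cl
Why: Silyl ether formation with the chloride and imidazole is selective for the secondary allylic hydroxyl over the hindered tertiary one.

Step 13
Reactants: 17 (1R,3aR,7S)-7-[(tert-butyldimethylsilyl)oxy]-3a,6-dimethyl-1-(propan-2-yl)-1,2,3,3a,4,7-hexahydroazulen-1-ol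
Product: 18 C6–C7 epoxide of 17 (epoxide oxygen trans to the C8 silyloxy group and to the C4 methyl)
Conditions: mCPBA (1.05 equiv), NaHCO3, CH2Cl2, −20 °C
Reagents that add atoms: 3-chloroperbenzoic acid, OOC(=O)c1cccc(Cl)c1
Why: Peracid (Prilezhaev) epoxidation should take the accessible, more electron-rich C6=C7 bond (C9=C10 is flanked by two fully substituted carbons and two allylic oxygens) from the face opposite the bulky allylic silyl ether and the C4 methyl.

Step 14
Reactants: 18 C6–C7 epoxide of 17
Product: 20 C9 alcohol (C9–OH and C10–H both on the face opposite the C4 methyl; trans ring fusion; C8–OTBS trans to C9–OH), via alkylborane 19 (not isolated)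
Conditions: BH3·THF, THF, 0 °C to rt; then NaBO3·4H2O, H2O, rt
Reagents that add atoms: borane (as BH3·THF), B; sodium perborate, [Na+].[O-]OB=O
Why: Hydroboration–oxidation adds H and OH syn with boron at the less substituted C9; attack on the face opposite the C4 methyl, the C8 silyl ether and the C1 oxygen (as in hydroboration of alkenes next to an angular methyl in steroids) sets C9 and C10 together, and the oxidation goes with retention.

Step 15
Reactants: 20 C9 alcohol; 21 4-[(tert-butyldimethylsilyl)oxy]benzoic acid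
Product: 22 C9 4-[(tert-butyldimethylsilyl)oxy]benzoate of 20
Conditions: DCC, DMAP (0.5 equiv), CH2Cl2, rt
Reagents that add atoms: 4-[(tert-butyldimethylsilyl)oxy]benzoic acid (compound 21), CC(C)(C)[Si](C)(C)Oc1ccc(cc1)C(=O)O
Why: Steglich esterification acylates the only free secondary hydroxyl, the tertiary C1–OH being unreactive and C8–OH being silylated.

Step 16
Reactants: 22 C9 4-[(tert-butyldimethylsilyl)oxy]benzoate of 20
Product: 23 CNP0290052.1, (1R,4R,6S,7R,8S,9R,10S) in the locants of the plan
Conditions: Bu4NF, AcOH (1:1), THF, 0 °C to rt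
Reagents that add atoms: none
Why: Fluoride-induced desilylation removes the aryl and the secondary silyl ether, and the acetic acid buffer keeps the medium near neutral so that acyl migration to the C8 oxygen, Payne rearrangement and epoxide opening should be avoided.

Compound list
1 | nerol, (2Z)-3,7-dimethylocta-2,6-dien-1-ol | CC(C)=CCC/C(C)=C\CO | starting material
2 | [(1S,2R)-2-methyl-2-(4-methylpent-3-en-1-yl)cyclopropyl]methanol | CC(C)=CCC[C@]1(C)C[C@@H]1CO | intermediate
3 | (1S,2R)-2-methyl-2-(4-methylpent-3-en-1-yl)cyclopropane-1-carbaldehyde (not isolated) | CC(C)=CCC[C@]1(C)C[C@@H]1C=O | intermediate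
4 | (1S,2R)-2-methyl-2-(4-methylpent-3-en-1-yl)cyclopropane-1-carboxylic acid | CC(C)=CCC[C@]1(C)C[C@@H]1C(=O)O | intermediate
5 | dilithium 1-[(1S,2R)-2-methyl-2-(4-methylpent-3-en-1-yl)cyclopropyl]ethane-1,1-diolate (not isolated) | CC(C)=CCC[C@]1(C)C[C@@H]1C(C)(O[Li])O[Li] | intermediate
6 | 1-[(1S,2R)-2-methyl-2-(4-methylpent-3-en-1-yl)cyclopropyl]ethan-1-one | CC(C)=CCC[C@]1(C)C[C@@H]1C(C)=O | intermediate
7 | 5-{2-[(1R,2S)-2-acetyl-1-methylcyclopropyl]ethyl}-3,3-dimethyl-1,2,4-trioxolane, ozonide of 6 (not isolated) | CC1(C)OOC(CC[C@]2(C)C[C@@H]2C(C)=O)O1 | intermediate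
8 | 3-[(1R,2S)-2-acetyl-1-methylcyclopropyl]propanal | O=CCC[C@]1(C)C[C@@H]1C(C)=O | intermediate
9 | 1-[(1S,2R)-2-(3-hydroxypent-4-yn-1-yl)-2-methylcyclopropyl]ethan-1-one (both carbinol epimers) | C#CC(O)CC[C@]1(C)C[C@@H]1C(C)=O | intermediate
10 | 5-[(1R,2R)-1-methyl-2-(prop-1-en-2-yl)cyclopropyl]pent-1-yn-3-ol (both carbinol epimers) | C#CC(O)CC[C@]1(C)C[C@@H]1C(C)=C | intermediate
11 | 5-[(1R,2R)-1-methyl-2-(prop-1-en-2-yl)cyclopropyl]pent-1-yn-3-one | C#CC(=O)CC[C@]1(C)C[C@@H]1C(C)=C | intermediate
12 | (3aR)-3a,6-dimethyl-3,3a,4,7-tetrahydroazulen-1(2H)-one | O=C1CC[C@]2(C)CC=C(C)CC=C12 | intermediate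
13 | (1R,3aR)-3a,6-dimethyl-1-(propan-2-yl)-1,2,3,3a,4,7-hexahydroazulen-1-ol | CC(C)[C@]1(O)CC[C@]2(C)CC=C(C)CC=C21 | intermediate
14 | (1R,3aR)-3a,6-dimethyl-1-(propan-2-yl)-1,2,3,3a,4,7-hexahydroazulene-1,7-diol, both C8 epimers (not isolated) | CC(C)[C@]1(O)CC[C@]2(C)CC=C(C)C(O)C=C21 | intermediate
15 | (1R,3aR)-1-hydroxy-3a,6-dimethyl-1-(propan-2-yl)-2,3,3a,4-tetrahydroazulen-7(1H)-one | CC(C)[C@]1(O)CC[C@]2(C)CC=C(C)C(=O)C=C21 | intermediate
16 | (1R,3aR,7S)-3a,6-dimethyl-1-(propan-2-yl)-1,2,3,3a,4,7-hexahydroazulene-1,7-diol | CC(C)[C@]1(O)CC[C@]2(C)CC=C(C)[C@@H](O)C=C21 | intermediate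
17 | (1R,3aR,7S)-7-[(tert-butyldimethylsilyl)oxy]-3a,6-dimethyl-1-(propan-2-yl)-1,2,3,3a,4,7-hexahydroazulen-1-ol | CC(C)[C@]1(O)CC[C@]2(C)CC=C(C)[C@@H](O[Si](C)(C)C(C)(C)C)C=C21 | intermediate
18 | C6–C7 epoxide of 17, epoxide oxygen trans to the C8 silyloxy group and to the C4 methyl | CC(C)[C@]1(O)CC[C@]2(C)C[C@@H]3O[C@]3(C)[C@@H](O[Si](C)(C)C(C)(C)C)C=C21 | intermediate
19 | C9 borane adduct of 18, boron and C10–H on the face opposite the C4 methyl (not isolated) | CC(C)[C@]1(O)CC[C@]2(C)C[C@@H]3O[C@]3(C)[C@@H](O[Si](C)(C)C(C)(C)C)[C@H](B)[C@H]21 | intermediate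
20 | C9 alcohol: C1,C9-diol with C8–OTBS and C6–C7 epoxide, trans-fused, C9–OH trans to C8–OTBS | CC(C)[C@]1(O)CC[C@]2(C)C[C@@H]3O[C@]3(C)[C@@H](O[Si](C)(C)C(C)(C)C)[C@H](O)[C@H]21 | intermediate
21 | 4-[(tert-butyldimethylsilyl)oxy]benzoic acid | CC(C)(C)[Si](C)(C)Oc1ccc(cc1)C(=O)O | starting material
22 | C9 4-[(tert-butyldimethylsilyl)oxy]benzoate of 20 | CC(C)[C@]1(O)CC[C@]2(C)C[C@@H]3O[C@]3(C)[C@@H](O[Si](C)(C)C(C)(C)C)[C@H](OC(=O)c3ccc(O[Si](C)(C)C(C)(C)C)cc3)[C@H]21 | intermediate
23 | CNP0290052.1 | CC(C)[C@]1(O)CC[C@]2(C)C[C@@H]3O[C@]3(C)[C@@H](O)[C@H](OC(=O)c3ccc(O)cc3)[C@H]21 | target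

Total step count: 16. Longest linear sequence: 16 steps (1 to 23); compound 21 is used as bought.

Steps most likely to fail

Step 8. The catalyst may open the less hindered C5–C6 bond, or fail to pass the fully substituted carbon C4 on to the alkyne, so that alkyne oligomerisation or the (3+2) course takes over. The fallback sets out from 10 and comes back at 12. Partial hydrogenation of the alkyne of 10 (H2, Pd/CaCO3 poisoned with Pb(OAc)2, quinoline) should give the allylic alcohol 5-[(1R,2R)-1-methyl-2-(prop-1-en-2-yl)cyclopropyl]pent-1-en-3-ol F1, and Dess–Martin oxidation the vinyl ketone 5-[(1R,2R)-1-methyl-2-(prop-1-en-2-yl)cyclopropyl]pent-1-en-3-one F2. The [Rh(CO)2Cl]2-catalysed (5+2) cycloaddition with an alkene held on a ring-carbon tether cis to the vinyl group, the partner shown for this tether position, should then give the saturated bicyclic ketone (3aR)-3a,6-dimethyl-3,3a,4,7,8,8a-hexahydroazulen-1(2H)-one F3; either C10 epimer serves. Thermodynamic silylation (Me3SiOTf, Et3N) should give the more substituted silyl enol ether {[(3aR)-3a,6-dimethyl-2,3,3a,4,7,8-hexahydroazulen-1-yl]oxy}(trimethyl)silane F4, and Saegusa–Ito oxidation with Pd(OAc)2, in which only C9 offers a β-hydrogen, restores the C9=C10 bond and gives 12.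

Step 14. Addition of borane to the hindered C9=C10 bond may be slow enough for reductive opening of the epoxide to compete, or may take place from the wrong face. The fallback sets out from 18 and comes back at 20. Dihydroxylation with OsO4 in pyridine on the same open face should give the C9,C10-cis-diol of 18 F5. 1,1′-Thiocarbonyldiimidazole should close the C9,C10-cyclic thionocarbonate F6, since the C1 hydroxyl is trans to the C10 oxygen and cannot take part. Barton deoxygenation (Bu3SnH, AIBN, toluene, 80 °C) cleaves the C–O bond at the tertiary carbon C10, the radical should take hydrogen on the face opposite the C4 methyl, and mild methanolysis (K2CO3, MeOH) of the remaining thiocarbonate frees the C9 hydroxyl to give 20.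

Step 11. The two alkenyl flanks of the ketone may be too alike for the catalyst, which would mean poor facial selectivity. The fallback sets out from 15 and comes back at 16. Luche reduction (NaBH4, CeCl3·7H2O, MeOH, −78 °C) under substrate control should give both C8 carbinols, from which 16 is separated. The unwanted epimer (1R,3aR,7R)-3a,6-dimethyl-1-(propan-2-yl)-1,2,3,3a,4,7-hexahydroazulene-1,7-diol F7 is inverted by Mitsunobu reaction (4-nitrobenzoic acid, PPh3, diisopropyl azodicarboxylate) to the (7S) 4-nitrobenzoate F8, and methanolysis (K2CO3, MeOH) gives 16.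

Further compounds
F1 | step 8 | 5-[(1R,2R)-1-methyl-2-(prop-1-en-2-yl)cyclopropyl]pent-1-en-3-ol (both carbinol epimers) | C=CC(O)CC[C@]1(C)C[C@@H]1C(C)=C
F2 | step 8 | 5-[(1R,2R)-1-methyl-2-(prop-1-en-2-yl)cyclopropyl]pent-1-en-3-one | C=CC(=O)CC[C@]1(C)C[C@@H]1C(C)=C
F3 | step 8 | (3aR)-3a,6-dimethyl-3,3a,4,7,8,8a-hexahydroazulen-1(2H)-one (C10 epimers) | O=C1CC[C@]2(C)CC=C(C)CCC12
F4 | step 8 | {[(3aR)-3a,6-dimethyl-2,3,3a,4,7,8-hexahydroazulen-1-yl]oxy}(trimethyl)silane | C[Si](C)(C)OC1=C2CCC(C)=CC[C@@]2(C)CC1
F5 | step 14 | C9,C10-cis-diol of 18, both hydroxyls on the face opposite the C4 methyl | CC(C)[C@]1(O)CC[C@]2(C)C[C@@H]3O[C@]3(C)[C@@H](O[Si](C)(C)C(C)(C)C)[C@H](O)[C@]21O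
F6 | step 14 | C9,C10-cyclic thionocarbonate of F5 | CC(C)[C@]1(O)CC[C@]2(C)C[C@@H]3O[C@]3(C)[C@@H](O[Si](C)(C)C(C)(C)C)[C@H](OC(=S)O4)[C@]214
F7 | step 11 | (1R,3aR,7R)-3a,6-dimethyl-1-(propan-2-yl)-1,2,3,3a,4,7-hexahydroazulene-1,7-diol | CC(C)[C@]1(O)CC[C@]2(C)CC=C(C)[C@H](O)C=C21
F8 | step 11 | (1R,3aR,7S)-1-hydroxy-3a,6-dimethyl-1-(propan-2-yl)-1,2,3,3a,4,7-hexahydroazulen-7-yl 4-nitrobenzoate | CC(C)[C@]1(O)CC[C@]2(C)CC=C(C)[C@@H](OC(=O)c3ccc(cc3)[N+](=O)[O-])C=C21
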